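- The constant I would carry from the two runs is the product leak (racemisation), and you asked for a quick number, so here is what it gives for the autumn flask.

| flask | left-handed substrate | right-handed substrate | coupling partner | precatalyst | remark | time |
|---|---|---|---|---|---|---|
| autumn | 0.10 M | 0.10 M | 0.22 M | 2 mM | the very flask that is asked about, followed so far |  |
| midnight | 0.10 M | 0.10 M | 0.22 M | 4 mM | run made earlier |  |
| flask | 0.10 M | 0.10 M | 0.220 M | 2.0 mM |  | 6.0 h |

autumn run (percent of the left-handed substrate and right-handed substrate together charged)

| time / min | left-handed product / % | right-handed product / % | left-handed substrate / % |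
|---|---|---|---|
| 6.00 | 1.8 | 0.4 | 47.9 |
| 8.00 | 3.1 | 0 | 46.1 |
| 12.0 | 7.3 | 0 | 43.7 |
| 20.0 | 13.2 | 0.1 | 37.0 |
| 30.0 | 20.9 | 1.4 | 31.2 |
| 50.0 | 32.8 | 2.0 | 22.0 |
| 80.0 | 43.2 | 3.4 | 16.5 |

midnight run (percent of the left-handed substrate and right-handed substrate together charged)

| time / h | left-handed product / % | right-handed product / % | left-handed substrate / % |
|---|---|---|---|
| 0.333 | 21.8 | 1.3 | 30.9 |
| 0.500 | 31.0 | 2.0 | 21.6 |
| 0.833 | 43.7 | 3.6 | 13.4 |
| 1.33 | 53.3 | 6.0 | 9.2 |
| 2.00 | 61.5 | 8.3 | 7.4 |
| 3.00 | 67.0 | 12.2 | 5.8 |
| 4.00 | 69.0 | 14.6 | 5.4 |

(each reading ± 0.5 percentage points)

1. left-handed product and right-handed product together, in percent of the left-handed substrate and right-handed substrate charged together, at 6.0 h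
2. excess of left-handed product over right-handed product in the product at 6.0 h
3. whether the exchange between left-handed substrate and right-handed substrate keeps pace with the reaction: how far the product's excess at 6.0 h gets from its value without exchange to its value with instant exchange (above 80% keeps pace, below 20% hardly takes part, else lags behind)

- catalyst is single-handed; left-handed substrate and right-handed substrate are mirror images of each other, charged as a racemate, each of them at the stated concentration
- the numbers in the tables scatter with a standard deviation of 0.5 percentage points
- an excess is the difference of the two amounts in percent of their sum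
- an excess is below zero if the other one leads

- In the midnight run, right-handed product climbs steadily late on, from 8.3% at 2.00 h to 14.6% at 4.00 h. Dividing that rise by the mean gap between the two products gives 0.0586 h⁻¹, the share of that gap crossing over per hour. It is a high reading, since the rise also holds right-handed product made directly.
- Between 3.00 h and 4.00 h of the midnight run, left-handed product is made 1.63 times faster than the leak takes it away, and this ratio is what drifts. Left-handed substrate in that run meanwhile goes from 5.8% to 5.4% while left-handed product gains 2 percentage points, so exchange is refilling it, and I say it keeps pace.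
- Total product of 46.6% at 80.0 min in autumn matches 47.3% at 0.833 h in midnight, so the midnight run reaches that total 1.60 times faster than autumn. The asked time therefore maps to 3.75 h there, near the last reading at 4.00 h, so I take that reading's total of 83.6% as my number.
- I take the leak to run on clock hours, whatever the catalyst, so the midnight excess of 65.1% at 4.00 h decays for the 2.00 h that the autumn flask runs beyond that time, to about 51.5%, an estimate on the low side.
- Your hunch, the forecast, says 81% and 66%, and its verdict on the exchange is lags behind, in its words “so exchange lags behind”.
- The flask gives 84.5% and 56.3%, and the exchange keeps pace, 93% of the way.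

    coupling partner + catalyst + left-handed substrate → catalyst + left-handed product (k = 79.0 L² mol⁻² min⁻¹)
    coupling partner + catalyst + right-handed substrate → catalyst + right-handed product (k = 2.50 L² mol⁻² min⁻¹)
    left-handed substrate ⇌ right-handed substrate (k = 0.0100 min⁻¹)
    left-handed product ⇌ right-handed product (k = 9.10 × 10⁻⁴ min⁻¹)
    coupling partner + precatalyst → catalyst + spent reagent (k = 0.330 L mol⁻¹ min⁻¹)

- At 6.00 h left-handed product in this flask is made 1.11 times faster than it is used up, against 12.0 times faster at 1.08 h. My leak, applied to its 66.0% of left-handed and 18.5% of right-handed product, moves 0.0278 h⁻¹ of the charge across. In the neighbour charged with 0.055 M of coupling partner, which at 6.0 h holds 20.6% and 5.14% of the products at an excess of 60.1%, the same leak moves 0.00906 h⁻¹.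

The numbers in the tables are simulated with made-up constants; scatter was added.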